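The pyranone ring is closed late, between the carbonyl carbon C4 and the stereogenic C3. The route exploits the free 4'-hydroxyl of ring B, which stands para to C3. A racemic benzylic sulfone at C3 loses sulfinate under mild base and gives a ring-B p-quinone methide whose exocyclic carbon is C3. A chiral triazolylidene turns the ring-A aldehyde (the future C4) into an acyl anion equivalent that adds 1,6 to this carbon. One operation thus forms C3–C4, closes the ring, re-aromatises ring B and sets C3 stereoconvergently. The precursor is an open 2-(2-aryl-2-tosylethoxy)benzaldehyde that already carries both prenyl groups.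

Key step: step 7

Remark 1: the THP acetal carbon (4–7) and the benzylic carbon that becomes C3 (5–8) are used as racemates or diastereomer mixtures and carry no descriptor in the SMILES; step 6 removes the first and step 7 erases the second.
Remark 2: which antipode of the aminoindanol-derived triazolium salt leads to 3S cannot be assigned with certainty beforehand; it is assumed to be fixed by a small-scale cyclisation of 8, both antipodes being commercially available.

Step 1
Reactants: 1 5-bromo-2,4-dihydroxybenzaldehyde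
Product: 2 5-bromo-2-hydroxy-4-[(triisopropylsilyl)oxy]benzaldehyde
Conditions: TIPSCl (1.05 equiv), imidazole (2 equiv), CH2Cl2, 0 °C → rt
Reagents that add atoms: chlorotriisopropylsilane CC(C)[Si](Cl)(C(C)C)C(C)C
Why: Regioselective O-silylation of a phenol: the 2-OH is tied up in a hydrogen bond to the formyl group and is the poorer nucleophile, so the bulky chlorosilane should react at the 4-OH only.

Step 2
Reactants: 3 3-bromo-4-hydroxybenzaldehyde
Product: 4 3-bromo-4-(oxan-2-yloxy)benzaldehyde
Conditions: 3,4-dihydro-2H-pyran (1.5 equiv), PPTS (5 mol%), CH2Cl2, rt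
Reagents that add atoms: 3,4-dihydro-2H-pyran C1=COCCC1
Why: Acid-catalysed tetrahydropyranylation (acetal formation from an enol ether) masks the ring-B phenol in a base-stable form that the acid of step 6 removes again; the acetal carbon forms as a racemate and plays no part later.

Step 3
Reactants: 4 3-bromo-4-(oxan-2-yloxy)benzaldehyde
Product: 5 2-[2-bromo-4-(oxiran-2-yl)phenoxy]oxane
Conditions: Me3S+ I− (1.3 equiv), powdered KOH (2 equiv), MeCN (trace H2O), 60 °C
Reagents that add atoms: trimethylsulfonium iodide C[S+](C)C.[I-]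
Why: Corey–Chaykovsky epoxidation: the sulfonium ylide adds to the aldehyde and the betaine closes to the terminal epoxide with loss of dimethyl sulfide; the benzylic centre forms racemic, which is intended because step 7 erases it.

Step 4
Reactants: 2 5-bromo-2-hydroxy-4-[(triisopropylsilyl)oxy]benzaldehyde; 5 2-[2-bromo-4-(oxiran-2-yl)phenoxy]oxane
Product: 6 5-bromo-2-{2-[3-bromo-4-(oxan-2-yloxy)phenyl]-2-hydroxyethoxy}-4-[(triisopropylsilyl)oxy]benzaldehyde
Conditions: n-Bu4NBr (10 mol%), i-Pr2NEt (0.5 equiv), DMF, 80 °C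
Reagents that add atoms: none
Why: Base-catalysed phenol–epoxide ring opening (SN2 of the salicylaldehyde phenoxide at the unhindered terminal carbon) should give the 2-aryloxy-1-arylethanol; amine/onium catalysis in place of carbonate spares the aryl silyl ether, and the aldehyde is inert to these conditions.

Step 5
Reactants: 6 5-bromo-2-{2-[3-bromo-4-(oxan-2-yloxy)phenyl]-2-hydroxyethoxy}-4-[(triisopropylsilyl)oxy]benzaldehyde
Product: 7 2-{2-hydroxy-2-[3-(3-methylbut-2-en-1-yl)-4-(oxan-2-yloxy)phenyl]ethoxy}-5-(3-methylbut-2-en-1-yl)-4-[(triisopropylsilyl)oxy]benzaldehyde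
Conditions: prenylSnBu3 (2.6 equiv), Pd(PPh3)4 (10 mol%), degassed DMF, 100 °C
Reagents that add atoms: tributyl(3-methylbut-2-en-1-yl)stannane CCCC[Sn](CCCC)(CCCC)CC=C(C)C
Why: Twofold Stille coupling: the neutral conditions tolerate the aldehyde, the free alcohol, the acetal and the silyl ether, and transfer of the prenyl group through its α-carbon should place the linear 3-methylbut-2-enyl group at both aryl bromides.

Step 6
Reactants: 7 2-{2-hydroxy-2-[3-(3-methylbut-2-en-1-yl)-4-(oxan-2-yloxy)phenyl]ethoxy}-5-(3-methylbut-2-en-1-yl)-4-[(triisopropylsilyl)oxy]benzaldehyde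
Product: 8 2-{2-[4-hydroxy-3-(3-methylbut-2-en-1-yl)phenyl]-2-(4-methylbenzenesulfonyl)ethoxy}-5-(3-methylbut-2-en-1-yl)-4-[(triisopropylsilyl)oxy]benzaldehyde
Conditions: p-TolSO2H (3 equiv, freshly prepared), THF/H2O 9:1, rt; NaHCO3 wash
Reagents that add atoms: p-toluenesulfinic acid Cc1ccc(cc1)S(=O)O
Why: Acid-mediated SN1-type sulfinate substitution of a p-hydroxybenzylic alcohol: the sulfinic acid first hydrolyses the THP acetal, then ionises the benzylic alcohol to a protonated quinone methide and traps it at sulfur to give the racemic, bench-stable sulfone, while an acid of this strength at room temperature should neither cyclise the o-prenylphenols nor cleave the aryl TIPS ether.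

Step 7
Reactants: 8 2-{2-[4-hydroxy-3-(3-methylbut-2-en-1-yl)phenyl]-2-(4-methylbenzenesulfonyl)ethoxy}-5-(3-methylbut-2-en-1-yl)-4-[(triisopropylsilyl)oxy]benzaldehyde
Product: 10 (3S)-3-[4-hydroxy-3-(3-methylbut-2-en-1-yl)phenyl]-6-(3-methylbut-2-en-1-yl)-7-[(triisopropylsilyl)oxy]-2,3-dihydro-4H-chromen-4-one, via ring-B p-quinone methide 9 (not isolated)
Conditions: aminoindanol-derived N-C6F5 triazolium tetrafluoroborate (20 mol%, antipode as in remark 2), i-Pr2NEt (1.2 equiv), 4 Å MS, toluene, 0 °C → rt; then AcOH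
Reagents that add atoms: none
Why: Proposed new method: the amine deprotonates the 4'-OH and the phenoxide expels p-toluenesulfinate in a reversible 1,6-elimination to give the achiral p-quinone methide 9, while the triazolylidene adds to the aldehyde and forms a Breslow intermediate that attacks the exocyclic methide carbon (the future C3) in an intramolecular 1,6-addition, after which ring B re-aromatises and the adduct releases the carbene and the C4 ketone. The closest known reactions are the enantioselective intramolecular Stetter cyclisation of salicylaldehyde-tethered Michael acceptors to 3-substituted chroman-4-ones and the intermolecular carbene-catalysed 1,6-addition of aldehydes to p-quinone methides; new is their combination on a quinone methide generated in situ from a sulfone. The pyranone ring closes in a 6-exo-trig mode, the acyl anion carbon attacking the exocyclic C=C of the quinone methide through the O–CH2 tether. The C3 stereocentre is set in the C–C bond-forming step by the chiral aminoindanol backbone of the carbene, which shields one face of the methide carbon; both enantiomers of 8 and both E/Z isomers of 9 converge on one product because the centre of 8 is erased in 9 and ring B ends as a freely rotating aryl group. The step needs the 1,6-addition to outrun tautomerisation of 9 to the 4-hydroxystyryl ether and needs the enolisable α-aryl ketone to keep its configuration: reversible re-addition of sulfinate keeps the concentration of 9 low, the silyl ether on the C7 oxygen keeps the aldehyde electrophilic where a free phenoxide would deactivate it, and the weak amine base with an acetic acid quench limits enolisation at C3.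

Step 8
Reactants: 10 (3S)-3-[4-hydroxy-3-(3-methylbut-2-en-1-yl)phenyl]-6-(3-methylbut-2-en-1-yl)-7-[(triisopropylsilyl)oxy]-2,3-dihydro-4H-chromen-4-one
Product: 11 (3S)-7-hydroxy-3-[4-hydroxy-3-(3-methylbut-2-en-1-yl)phenyl]-6-(3-methylbut-2-en-1-yl)-2,3-dihydro-4H-chromen-4-one
Conditions: Et3N·3HF (3 equiv), THF, 0 °C → rt; pH 7 buffer work-up
Reagents that add atoms: none
Why: Fluoride-induced desilylation of an aryl silyl ether; the weakly acidic amine hydrofluoride forms no enolate at C3 and does not add to the prenyl groups, so the 3S centre set in step 7 should pass into the target unchanged.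

Compound list
1 | 5-bromo-2,4-dihydroxybenzaldehyde | O=Cc1cc(Br)c(O)cc1O | starting material
2 | 5-bromo-2-hydroxy-4-[(triisopropylsilyl)oxy]benzaldehyde | O=Cc1cc(Br)c(O[Si](C(C)C)(C(C)C)C(C)C)cc1O | intermediate
3 | 3-bromo-4-hydroxybenzaldehyde | O=Cc1ccc(O)c(Br)c1 | starting material
4 | 3-bromo-4-(oxan-2-yloxy)benzaldehyde (racemic THP ether) | O=Cc1ccc(OC2CCCCO2)c(Br)c1 | intermediate
5 | 2-[2-bromo-4-(oxiran-2-yl)phenoxy]oxane (diastereomer mixture, racemic) | Brc1cc(C2CO2)ccc1OC1CCCCO1 | intermediate
6 | 5-bromo-2-{2-[3-bromo-4-(oxan-2-yloxy)phenyl]-2-hydroxyethoxy}-4-[(triisopropylsilyl)oxy]benzaldehyde (diastereomer mixture, racemic) | O=Cc1cc(Br)c(O[Si](C(C)C)(C(C)C)C(C)C)cc1OCC(O)c1ccc(OC2CCCCO2)c(Br)c1 | intermediate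
7 | 2-{2-hydroxy-2-[3-(3-methylbut-2-en-1-yl)-4-(oxan-2-yloxy)phenyl]ethoxy}-5-(3-methylbut-2-en-1-yl)-4-[(triisopropylsilyl)oxy]benzaldehyde (diastereomer mixture, racemic) | O=Cc1cc(CC=C(C)C)c(O[Si](C(C)C)(C(C)C)C(C)C)cc1OCC(O)c1ccc(OC2CCCCO2)c(CC=C(C)C)c1 | intermediate
8 | 2-{2-[4-hydroxy-3-(3-methylbut-2-en-1-yl)phenyl]-2-(4-methylbenzenesulfonyl)ethoxy}-5-(3-methylbut-2-en-1-yl)-4-[(triisopropylsilyl)oxy]benzaldehyde (racemic) | O=Cc1cc(CC=C(C)C)c(O[Si](C(C)C)(C(C)C)C(C)C)cc1OCC(c1ccc(O)c(CC=C(C)C)c1)S(=O)(=O)c1ccc(C)cc1 | intermediate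
9 | 5-(3-methylbut-2-en-1-yl)-2-{2-[3-(3-methylbut-2-en-1-yl)-4-oxocyclohexa-2,5-dien-1-ylidene]ethoxy}-4-[(triisopropylsilyl)oxy]benzaldehyde (ring-B p-quinone methide, E/Z mixture, not isolated) | O=Cc1cc(CC=C(C)C)c(O[Si](C(C)C)(C(C)C)C(C)C)cc1OCC=C1C=CC(=O)C(CC=C(C)C)=C1 | intermediate
10 | (3S)-3-[4-hydroxy-3-(3-methylbut-2-en-1-yl)phenyl]-6-(3-methylbut-2-en-1-yl)-7-[(triisopropylsilyl)oxy]-2,3-dihydro-4H-chromen-4-one | CC(C)=CCc1cc([C@H]2COc3cc(O[Si](C(C)C)(C(C)C)C(C)C)c(CC=C(C)C)cc3C2=O)ccc1O | intermediate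
11 | (3S)-7-hydroxy-3-[4-hydroxy-3-(3-methylbut-2-en-1-yl)phenyl]-6-(3-methylbut-2-en-1-yl)-2,3-dihydro-4H-chromen-4-one | CC(C)=CCc1cc([C@H]2COc3cc(O)c(CC=C(C)C)cc3C2=O)ccc1O | target

Total step count: 8. Longest linear sequence: 7 steps (3 → 4 → 5 → 6 → 7 → 8 → 10 → 11, steps 2 to 8).

Steps most likely to fail

Step 7 (Proposed new method). The quinone methide 9 may tautomerise to the 4-hydroxystyryl aryl ether or oligomerise before the acyl anion equivalent is formed, or the product may lose its configuration by base-mediated enolisation at C3. The fallback uses known chemistry and the same C3–C4 ring closure; it sets out from 7. Dess–Martin oxidation of the carbinol should give keto aldehyde F1. An achiral triazolium salt with DBU should effect the intramolecular crossed aldehyde–ketone benzoin cyclisation to racemic 3-hydroxychromanone F2. Dehydration (SOCl2, pyridine, 0 °C) should give isoflavone F3. Asymmetric transfer hydrogenation with a Ru(II)–TsDPEN catalyst (HCO2H/Et3N) reduces the enone C=C and then the ketone under dynamic kinetic resolution, and should give cis-(3S,4S)-isoflavan-4-ol F4. Dess–Martin oxidation should return the ketone as THP-protected (3S)-isoflavanone F5 without touching C3. PPTS in MeOH then removes the THP group and the route is rejoined at 10.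

Step 4. The phenoxide may attack the benzylic epoxide carbon, since the p-alkoxyaryl group favours SN1-like opening, and the aryl silyl group may be transferred or lost at 80 °C. The fallback sets out from 2. Purchased 2-bromo-1-(3-bromo-4-hydroxyphenyl)ethan-1-one F6 is converted into its THP ether F7 (dihydropyran, PPTS). O-Alkylation of 2 with F7 (K2CO3, acetone, rt) should give keto aldehyde F8, in which the C–O bond can only form at the CH2 carbon. NaBH4 reduces both carbonyl groups to diol F9, and TEMPO/PhI(OAc)2 should re-oxidise only the primary benzylic alcohol, which rejoins the route at 6.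

Step 5. Allylic transposition during coupling may give 1,1-dimethylallyl isomers, and slow oxidative addition at the bromide flanked by the OTIPS group may leave mono-coupled material. The fallback sets out from 6. Twofold Stille coupling with allyltributylstannane, which has no regiochemical ambiguity, should give bis-allyl compound F10. Olefin cross-metathesis with 2-methylbut-2-ene (second-generation Grubbs catalyst, CH2Cl2, 40 °C) should convert both allyl groups into prenyl groups and rejoin the route at 7.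

Further compounds
F1 | step 7 | 5-(3-methylbut-2-en-1-yl)-2-{2-[3-(3-methylbut-2-en-1-yl)-4-(oxan-2-yloxy)phenyl]-2-oxoethoxy}-4-[(triisopropylsilyl)oxy]benzaldehyde | O=Cc1cc(CC=C(C)C)c(O[Si](C(C)C)(C(C)C)C(C)C)cc1OCC(=O)c1ccc(OC2CCCCO2)c(CC=C(C)C)c1
F2 | step 7 | 3-hydroxy-6-(3-methylbut-2-en-1-yl)-3-[3-(3-methylbut-2-en-1-yl)-4-(oxan-2-yloxy)phenyl]-7-[(triisopropylsilyl)oxy]-2,3-dihydro-4H-chromen-4-one (racemic at C3) | CC(C)=CCc1cc(C2(O)COc3cc(O[Si](C(C)C)(C(C)C)C(C)C)c(CC=C(C)C)cc3C2=O)ccc1OC1CCCCO1
F3 | step 7 | 6-(3-methylbut-2-en-1-yl)-3-[3-(3-methylbut-2-en-1-yl)-4-(oxan-2-yloxy)phenyl]-7-[(triisopropylsilyl)oxy]-4H-chromen-4-one | CC(C)=CCc1cc(C2=COc3cc(O[Si](C(C)C)(C(C)C)C(C)C)c(CC=C(C)C)cc3C2=O)ccc1OC1CCCCO1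
F4 | step 7 | (3S,4S)-6-(3-methylbut-2-en-1-yl)-3-[3-(3-methylbut-2-en-1-yl)-4-(oxan-2-yloxy)phenyl]-7-[(triisopropylsilyl)oxy]-3,4-dihydro-2H-chromen-4-ol (cis) | CC(C)=CCc1cc([C@H]2COc3cc(O[Si](C(C)C)(C(C)C)C(C)C)c(CC=C(C)C)cc3[C@H]2O)ccc1OC1CCCCO1
F5 | step 7 | (3S)-6-(3-methylbut-2-en-1-yl)-3-[3-(3-methylbut-2-en-1-yl)-4-(oxan-2-yloxy)phenyl]-7-[(triisopropylsilyl)oxy]-2,3-dihydro-4H-chromen-4-one | CC(C)=CCc1cc([C@H]2COc3cc(O[Si](C(C)C)(C(C)C)C(C)C)c(CC=C(C)C)cc3C2=O)ccc1OC1CCCCO1
F6 | step 4 | 2-bromo-1-(3-bromo-4-hydroxyphenyl)ethan-1-one (purchased) | O=C(CBr)c1ccc(O)c(Br)c1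
F7 | step 4 | 2-bromo-1-[3-bromo-4-(oxan-2-yloxy)phenyl]ethan-1-one | O=C(CBr)c1ccc(OC2CCCCO2)c(Br)c1
F8 | step 4 | 5-bromo-2-{2-[3-bromo-4-(oxan-2-yloxy)phenyl]-2-oxoethoxy}-4-[(triisopropylsilyl)oxy]benzaldehyde | O=Cc1cc(Br)c(O[Si](C(C)C)(C(C)C)C(C)C)cc1OCC(=O)c1ccc(OC2CCCCO2)c(Br)c1
F9 | step 4 | 1-[3-bromo-4-(oxan-2-yloxy)phenyl]-2-{4-bromo-2-(hydroxymethyl)-5-[(triisopropylsilyl)oxy]phenoxy}ethan-1-ol | OCc1cc(Br)c(O[Si](C(C)C)(C(C)C)C(C)C)cc1OCC(O)c1ccc(OC2CCCCO2)c(Br)c1
F10 | step 5 | 2-{2-hydroxy-2-[4-(oxan-2-yloxy)-3-(prop-2-en-1-yl)phenyl]ethoxy}-5-(prop-2-en-1-yl)-4-[(triisopropylsilyl)oxy]benzaldehyde | O=Cc1cc(CC=C)c(O[Si](C(C)C)(C(C)C)C(C)C)cc1OCC(O)c1ccc(OC2CCCCO2)c(CC=C)c1
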